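The hydroazulene is disconnected at C7–C8 and C1–C10. In the seven-membered ring (C1, C5–C10) the oxygenated C5–C6 unit and the C8–C9 epoxide flank the lone methylene C7, and quaternary C1 sits next to C10: the imprint of a cyclohepta-1,4-diene. From (S)-terpinen-4-ol 1, whose carbinol carbon becomes C4, the precursor is made: the bis(triethylsilyl) dienol ether 8 of an acetylcyclopentenol. In one operation, rhodium-carbenoid cyclopropanation of 8 by methyl 2-diazobut-3-enoate 13 and Cope rearrangement of the cis-divinylcyclopropane close that ring, set C1 and leave C5=C6 as a silyl enol ether and C8=C9 as an enoate.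

Key step: step 8

Atom labels: C1 = ring-fusion carbon bearing methyl; C2, C3 = cyclopentane CH2; C4 = isopropyl carbinol; C5 = ring-fusion CH; C6 = benzoate carbon; C7 = CH2; C8 (methyl) and C9 = epoxide carbons; C10 = CH2. β is the face of the C1 methyl group, α the opposite face.

Assumption: Rh2(S-DOSP)4 is taken to be the catalyst enantiomer that sends the carbenoid to the Si face of C6 of diene 8 (cyclopropane 14 as drawn); if its sense proves opposite, Rh2(R-DOSP)4 replaces it with nothing else changed.

**Step 1**
Reactants: 1 (S)-terpinen-4-ol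
Product: 4 (5R)-5-hydroxy-2-methyl-5-(propan-2-yl)cyclopent-1-ene-1-carbaldehyde, via ozonide 2 (not isolated), via keto aldehyde 3 (not isolated)
Conditions: O3, CH2Cl2, −78 °C; Me2S, −78 °C → rt; then piperidine (cat.), AcOH (cat.), toluene, 50 °C
Reagents that add atoms: ozone, [O-][O+]=O
Why: Ozonolysis with reductive work-up opens the only alkene to keto aldehyde 3, and the piperidinium acetate aldol condensation then closes the five-membered ring through the aldehyde enamine attacking the methyl ketone (dehydration follows), the usual course for 6-oxoheptanals, while the carbinol stereocentre is untouched.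

**Step 2**
Reactants: 4 cyclopentenecarbaldehyde; 5 methylmagnesium bromide
Product: 6 1-[(5R)-5-hydroxy-2-methyl-5-(propan-2-yl)cyclopent-1-en-1-yl]ethan-1-ol (both side-chain epimers)
Conditions: MeMgBr (2.5 equiv), THF, −78 → 0 °C; aq. NH4Cl
Reagents that add atoms: methylmagnesium bromide, C[Mg]Br
Why: Grignard 1,2-addition to the enal (one equivalent is spent on the tertiary alkoxide); the new carbinol centre forms as a mixture that is erased by the oxidation in step 3.

**Step 3**
Reactants: 6 allylic alcohol
Product: 7 1-[(5R)-5-hydroxy-2-methyl-5-(propan-2-yl)cyclopent-1-en-1-yl]ethan-1-one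
Conditions: Dess–Martin periodinane (1.3 equiv), CH2Cl2, 0 °C → rt
Reagents that add atoms: none
Why: Dess–Martin oxidation converts the secondary allylic alcohol into the methyl ketone and cannot touch the tertiary alcohol.

**Step 4**
Reactants: 7 acetylcyclopentenol
Product: 8 bis(triethylsilyl) dienol ether (tertiary silyl ether at C4, 2-silyloxydiene C7=C6–C5=C1)
Conditions: Et3SiOTf (2.6 equiv), Et3N (4 equiv), CH2Cl2, −78 → 0 °C
Reagents that add atoms: triethylsilyl trifluoromethanesulfonate, CC[Si](CC)(CC)OS(=O)(=O)C(F)(F)F
Why: Silyl triflate and amine effect soft enolisation of the methyl ketone at its kinetically preferred α′ methyl group to give the cross-conjugated 2-silyloxydiene and the same reagent silylates the hindered tertiary alcohol, triethylsilyl being chosen because it goes on where a bulkier silyl group is slow, still shields the β face of C5 later and comes off under mild fluoride.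

**Step 5**
Reactants: 9 methyl acetoacetate
Product: 10 methyl 2-diazo-3-oxobutanoate
Conditions: 4-acetamidobenzenesulfonyl azide (1.1 equiv), Et3N, MeCN, 0 °C → rt
Reagents that add atoms: 4-acetamidobenzenesulfonyl azide, CC(=O)Nc1ccc(cc1)S(=O)(=O)N=[N+]=[N-]
Why: Regitz diazo transfer from the sulfonyl azide to the doubly activated methylene.

**Step 6**
Reactants: 10 methyl 2-diazo-3-oxobutanoate
Product: 11 methyl 2-diazo-3-hydroxybutanoate (racemic)
Conditions: NaBH4, MeOH, 0 °C
Reagents that add atoms: none
Why: Borohydride reduces the ketone chemoselectively beside the ester-stabilised diazo group, and the racemic carbinol centre disappears in step 7.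

**Step 7**
Reactants: 11 methyl 2-diazo-3-hydroxybutanoate
Product: 13 methyl 2-diazobut-3-enoate, via dichlorophosphate 12 (not isolated)
Conditions: POCl3 (1.5 equiv), Et3N (4 equiv), CH2Cl2, 0 °C; cold filtration, used at once as a cold pentane solution
Reagents that add atoms: none
Why: The alcohol is activated as its dichlorophosphate and triethylamine effects E2 elimination toward the methyl group, the standard dehydration route to vinyldiazoacetates, and 13 is kept cold and used immediately because it cyclises to a pyrazole on standing.

**Step 8**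
Reactants: 8 bis(triethylsilyl) dienol ether; 13 methyl 2-diazobut-3-enoate
Product: 15 hydroazulene diene ester (C5=C6 triethylsilyl enol ether, C8=C9 alkene with CO2Me on C8, C4 silyl ether and C1 methyl both β), via cyclopropane 14 (not isolated)
Conditions: Rh2(S-DOSP)4 (2 mol %), hexanes, −78 °C → rt, slow addition of 13 (2.5 equiv); then 70 °C
Reagents that add atoms: none
Why: The donor/acceptor rhodium vinylcarbenoid from 13 cyclopropanates the terminal silyl enol ether C6=C7 of 8 on the Si face of C6 (carbenoid carbon = C8, vinyl cis to the cyclopentenyl group), and the cis-divinylcyclopropane 14 then undergoes a [3,3] shift in which C1–C10 forms as the strained, donor–acceptor-weakened C6–C8 bond breaks. The closest known reaction type is the rhodium-catalysed formal [4+3] cycloaddition of vinyldiazoacetates with 2-silyloxydienes (tandem cyclopropanation and divinylcyclopropane Cope rearrangement). The three-membered ring closes by concerted carbene [2+1] addition and the seven-membered ring by a suprafacial [3,3]-sigmatropic ring expansion through a boat transition state, so no Baldwin-type constraint applies. C1 is the only new stereocentre that survives (C6 and C8 return to sp2): the boat geometry forces C10 onto the face of C1 on which C8 was attached to C6, so the catalyst-set cyclopropane configuration is relayed to C1, α and anti to the C4 silyl ether, whose bulk works in the same direction. The step needs chemoselectivity for the terminal enol ether, secured because donor/acceptor carbenoids do not cyclopropanate the tetrasubstituted ring alkene, and attack at the carbenoid carbon in place of the vinyl terminus, favoured by the hydrocarbon solvent and carboxylate catalyst; gentle heating completes the rearrangement that the inward-pointing C1 methyl group slows.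

**Step 9**
Reactants: 15 hydroazulene diene ester
Product: 17 allylic alcohol (C8–CH2OH), via enal 16 (not isolated)
Conditions: iBu2AlH (2.5 equiv), CH2Cl2, −78 °C; aq. potassium sodium tartrate
Reagents that add atoms: none
Why: 1,2-Reduction of the conjugated ester by iBu2AlH at low temperature stops at the allylic alcohol and spares the silyl ether, the silyl enol ether and both alkenes, and the ester is removed before the C6 ketone is unveiled so that C7 never lies between a ketone and an enoate.

**Step 10**
Reactants: 17 allylic alcohol
Product: 19 C8-methyl diene (both silyl groups retained), via mesylate 18 (not isolated)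
Conditions: MsCl (1.3 equiv), Et3N (2 equiv), THF, −40 °C; then LiBHEt3 (3 equiv), −40 → 0 °C
Reagents that add atoms: none
Why: The primary allylic mesylate is displaced by hydride from LiBHEt3 in an SN2 reaction (direct attack at the unhindered CH2 is preferred over SN2′ at C9), a standard deoxygenation of allylic alcohols that leaves the C8 methyl group.

**Step 11**
Reactants: 19 C8-methyl diene
Product: 21 (3R,3aR,8aR)-3-hydroxy-6,8a-dimethyl-3-(propan-2-yl)-2,3,3a,5,8,8a-hexahydroazulen-4(1H)-one (trans-fused ketol), via silyloxy ketone 20 (not isolated)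
Conditions: HF·pyridine, pyridine, THF, −20 °C → rt
Reagents that add atoms: none
Why: Fluoride-assisted protodesilylation cleaves the enol ether first and the proton should reach C5 on the α face, because the C4 silyl ether and the C1 methyl group cover the β face and C6 moves away from the isopropyl group as C5 pyramidalises, which sets the trans ring fusion before the slower cleavage of the tertiary silyl ether at room temperature under buffered, non-basic conditions that avoid alkene migration, β-elimination and retro-aldol cleavage.

**Step 12**
Reactants: 21 trans-fused ketol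
Product: 22 (3R,3aS,4S,8aR)-6,8a-dimethyl-3-(propan-2-yl)-1,2,3,3a,4,5,8,8a-octahydroazulene-3,4-diol (C4 OH β, C6 OH α)
Conditions: Me4NBH(OAc)3 (5 equiv), MeCN/AcOH (1:1), −25 °C
Reagents that add atoms: none
Why: Evans–Saksena reduction, in which the C4 hydroxyl group exchanges onto boron and delivers hydride intramolecularly to the β face of the C6 ketone, which gives the 1,3-anti diol with the C6 hydroxyl group α.

**Step 13**
Reactants: 22 anti diol
Product: 23 8α,9α-epoxy diol
Conditions: VO(acac)2 (5 mol %), tBuOOH (1.5 equiv, decane solution), CH2Cl2, 0 °C → rt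
Reagents that add atoms: tert-butyl hydroperoxide, CC(C)(C)OO
Why: Hydroxyl-directed epoxidation with VO(acac)2 and tBuOOH, in which the homoallylic C6 hydroxyl group binds vanadium and delivers oxygen to the α face of C8=C9 (the C1 methyl group blocks the other face and the tertiary C4 hydroxyl group is too remote and hindered to compete), which sets C8 and C9.

**Step 14**
Reactants: 23 epoxy diol
Product: 24 8α,9α-epoxy-4β-hydroxydaucan-6α-yl benzoate (target, CNP0340059.1)
Conditions: Bz2O (1.5 equiv), DMAP (0.2 equiv), Et3N (3 equiv), CH2Cl2, 0 °C → rt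
Reagents that add atoms: benzoic anhydride, O=C(OC(=O)c1ccccc1)c1ccccc1
Why: DMAP-catalysed acyl transfer benzoylates the secondary C6 hydroxyl group selectively over the hindered tertiary C4 hydroxyl group, and the chloride-free anhydride conditions spare the epoxide.

**Compound list**
1 | (S)-terpinen-4-ol, (1S)-4-methyl-1-(propan-2-yl)cyclohex-3-en-1-ol | CC(C)[C@]1(O)CCC(C)=CC1 | starting material
2 | secondary ozonide of 1 (1,2,4-trioxolane across the former alkene carbons, mixture at the two new centres) | CC(C)[C@]1(O)CCC2(C)OOC(C1)O2 | intermediate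
3 | (3S)-3-hydroxy-6-oxo-3-(propan-2-yl)heptanal | CC(C)[C@@](O)(CC=O)CCC(C)=O | intermediate
4 | (5R)-5-hydroxy-2-methyl-5-(propan-2-yl)cyclopent-1-ene-1-carbaldehyde | CC(C)[C@]1(O)CCC(C)=C1C=O | intermediate
5 | methylmagnesium bromide | C[Mg]Br | starting material
6 | 1-[(5R)-5-hydroxy-2-methyl-5-(propan-2-yl)cyclopent-1-en-1-yl]ethan-1-ol (epimers at the side-chain carbinol) | CC(C)[C@]1(O)CCC(C)=C1C(C)O | intermediate
7 | 1-[(5R)-5-hydroxy-2-methyl-5-(propan-2-yl)cyclopent-1-en-1-yl]ethan-1-one | CC(C)[C@]1(O)CCC(C)=C1C(C)=O | intermediate
8 | triethyl({1-[(5R)-2-methyl-5-(propan-2-yl)-5-(triethylsilyloxy)cyclopent-1-en-1-yl]ethenyl}oxy)silane | CC(C)[C@]1(O[Si](CC)(CC)CC)CCC(C)=C1C(=C)O[Si](CC)(CC)CC | intermediate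
9 | methyl acetoacetate | CC(=O)CC(=O)OC | starting material
10 | methyl 2-diazo-3-oxobutanoate | CC(=O)C(=[N+]=[N-])C(=O)OC | intermediate
11 | methyl 2-diazo-3-hydroxybutanoate (racemic) | CC(O)C(=[N+]=[N-])C(=O)OC | intermediate
12 | methyl 3-(dichlorophosphoryloxy)-2-diazobutanoate (racemic) | CC(OP(=O)(Cl)Cl)C(=[N+]=[N-])C(=O)OC | intermediate
13 | methyl 2-diazobut-3-enoate | C=CC(=[N+]=[N-])C(=O)OC | intermediate
14 | methyl (1S,2R)-1-ethenyl-2-[(5R)-2-methyl-5-(propan-2-yl)-5-(triethylsilyloxy)cyclopent-1-en-1-yl]-2-(triethylsilyloxy)cyclopropane-1-carboxylate (vinyl and cyclopentenyl cis) | C=C[C@@]1(C(=O)OC)C[C@@]1(O[Si](CC)(CC)CC)C2=C(C)CC[C@@]2(O[Si](CC)(CC)CC)C(C)C | intermediate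
15 | methyl (3R,8aR)-8a-methyl-3-(propan-2-yl)-3,4-bis(triethylsilyloxy)-1,2,3,5,8,8a-hexahydroazulene-6-carboxylate | CC(C)[C@]1(O[Si](CC)(CC)CC)CC[C@]2(C)CC=C(C(=O)OC)CC(O[Si](CC)(CC)CC)=C21 | intermediate
16 | (3R,8aR)-8a-methyl-3-(propan-2-yl)-3,4-bis(triethylsilyloxy)-1,2,3,5,8,8a-hexahydroazulene-6-carbaldehyde | CC(C)[C@]1(O[Si](CC)(CC)CC)CC[C@]2(C)CC=C(C=O)CC(O[Si](CC)(CC)CC)=C21 | intermediate
17 | [(3R,8aR)-8a-methyl-3-(propan-2-yl)-3,4-bis(triethylsilyloxy)-1,2,3,5,8,8a-hexahydroazulen-6-yl]methanol | CC(C)[C@]1(O[Si](CC)(CC)CC)CC[C@]2(C)CC=C(CO)CC(O[Si](CC)(CC)CC)=C21 | intermediate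
18 | methanesulfonate of 17 | CC(C)[C@]1(O[Si](CC)(CC)CC)CC[C@]2(C)CC=C(COS(C)(=O)=O)CC(O[Si](CC)(CC)CC)=C21 | intermediate
19 | (3R,8aR)-6,8a-dimethyl-3-(propan-2-yl)-3,4-bis(triethylsilyloxy)-1,2,3,5,8,8a-hexahydroazulene | CC(C)[C@]1(O[Si](CC)(CC)CC)CC[C@]2(C)CC=C(C)CC(O[Si](CC)(CC)CC)=C21 | intermediate
20 | (3R,3aR,8aR)-6,8a-dimethyl-3-(propan-2-yl)-3-(triethylsilyloxy)-2,3,3a,5,8,8a-hexahydroazulen-4(1H)-one (C5 H α) | CC(C)[C@]1(O[Si](CC)(CC)CC)CC[C@]2(C)CC=C(C)CC(=O)[C@H]21 | intermediate
21 | (3R,3aR,8aR)-3-hydroxy-6,8a-dimethyl-3-(propan-2-yl)-2,3,3a,5,8,8a-hexahydroazulen-4(1H)-one | CC(C)[C@]1(O)CC[C@]2(C)CC=C(C)CC(=O)[C@H]21 | intermediate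
22 | (3R,3aS,4S,8aR)-6,8a-dimethyl-3-(propan-2-yl)-1,2,3,3a,4,5,8,8a-octahydroazulene-3,4-diol | CC(C)[C@]1(O)CC[C@]2(C)CC=C(C)C[C@H](O)[C@H]21 | intermediate
23 | 8α,9α-epoxide of 22 (epoxide oxygen, C6 OH and C5 H α; C4 OH and C1 methyl β) | CC(C)[C@]1(O)CC[C@]2(C)C[C@@H]3O[C@]3(C)C[C@H](O)[C@H]21 | intermediate
24 | 8α,9α-epoxy-4β-hydroxydaucan-6α-yl benzoate | CC(C)[C@]1(O)CC[C@]2(C)C[C@@H]3O[C@]3(C)C[C@H](OC(=O)c3ccccc3)[C@H]21 | target

Total step count: 14. Longest linear sequence: 11 steps (steps 1–4 and 8–14, from 1 to 24); the diazo branch (steps 5–7) joins at step 8.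

**Steps most likely to fail**

Step 8. The catalyst's facial preference and that of the substrate may oppose each other, or the carbenoid may add with the vinyl group trans to the cyclopentenyl group so that the rearrangement stalls. Either would give low conversion to the seven-membered ring or erosion of the C1 configuration, and slow capture by the hindered diene would let 13 decay. In the fallback, stereocontrol is handed to the substrate and the two events are separated. Setting out from 8 and 13, the achiral catalyst Rh2(OPiv)4 in pentane at −40 °C should give the cyclopropane as a mixture of ring diastereomers F1, which is isolated. Heating in toluene at 110–130 °C lets the cis and trans isomers interconvert through reversible opening of the donor–acceptor C6–C8 bond and drain through the divinylcyclopropane rearrangement, the C4 silyl ether alone then deciding the face of C1. The route is rejoined at 15.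

Step 11. The proton may reach C5 from the β face (cis ring fusion), C8=C9 may migrate into conjugation with the new ketone, or the C4 oxygen may be lost by β-elimination. In the fallback, the proton is delivered to a preformed enolate under steric control in place of acid-mediated tautomerisation. Setting out from 19, MeLi in THF at −20 °C should cleave only the enol silyl group and give the lithium enolate F2. A quench at −78 °C with 2,6-di-tert-butyl-4-methylphenol, a donor too bulky to pass the C4 silyl ether and too weak to equilibrate the ketone, should give 20, which is now isolated and checked. HF·pyridine then returns to the route at 21.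

Step 13. The new epoxide may be opened across the ring by the C4 hydroxyl group under the Lewis-acidic vanadium conditions, or face selectivity may be incomplete. In the fallback, the order of the last two steps is reversed and a metal-free oxidant is used. Setting out from 22, Bz2O and DMAP should give the C6 benzoate F3. Buffered peracid epoxidation (mCPBA, NaHCO3, CH2Cl2, 0 °C), with attack anti to the C1 methyl group, then arrives directly at 24.

**Further compounds**
F1 | step 8 | methyl 1-ethenyl-2-[(5R)-2-methyl-5-(propan-2-yl)-5-(triethylsilyloxy)cyclopent-1-en-1-yl]-2-(triethylsilyloxy)cyclopropane-1-carboxylate, mixture of ring diastereomers | C=CC1(C(=O)OC)CC1(O[Si](CC)(CC)CC)C2=C(C)CC[C@@]2(O[Si](CC)(CC)CC)C(C)C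
F2 | step 11 | lithium enolate of 20 (C5=C6 enolate, C4 silyl ether retained) | CC(C)[C@]1(O[Si](CC)(CC)CC)CC[C@]2(C)CC=C(C)CC([O-])=C21.[Li+]
F3 | step 13 | (3R,3aS,4S,8aR)-3-hydroxy-6,8a-dimethyl-3-(propan-2-yl)-1,2,3,3a,4,5,8,8a-octahydroazulen-4-yl benzoate | CC(C)[C@]1(O)CC[C@]2(C)CC=C(C)C[C@H](OC(=O)c3ccccc3)[C@H]21
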